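**Plan**
Ring labels: A = benzoate ring, B = aryl group on C2, C = orcinol-type aryl group on C3, D = benzo ring of the indenone (C3a, C4–C7, C7a).
Cuts, in order: five phenolic O–H (carried as isopropyl ethers) and C7–H (carried as C7–Br); C3–C3a of the indenone, giving a 2-aryl-1,3-diaryl-1,3-diketone; C1–C2 (enolate acylation); C2–ring B (ketone α-arylation); the ring A–O–ring B bond (SNAr).
Enabling feature: in ring D, C3a is ortho to the C4 oxygen and para to the C6 methoxyl. It is therefore the electron-rich carbon of a 3,5-dioxygenated benzoyl unit and can reach the ring C ketone carbon C3 through a five-membered ring. Both ortho carbons of ring C carry oxygen, so ring C cannot compete.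
Forward: rings A and B are joined and capped to an aryl bromide, which arylates the ring C acetophenone. The ring D acid chloride acylates the resulting deoxybenzoin. Acid closes the only new ring, then C7–Br is removed and the five ethers are cleaved.
Stereochemistry: the target has no stereocentre. C2 of the diketone and C2/C3 of the hydroxyindanone are transient and are erased by dehydration.

Key step: step 13

Assumption: the target SMILES carries no stereodescriptor, so the hindered aryl–indenone axes at C2 and C3 are taken as configurationally undefined and no axial control is planned.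

**Step 1**
Reactants: 1 methyl 2,6-dihydroxy-4-methylbenzoate
Product: 2 methyl 2-hydroxy-6-isopropoxy-4-methylbenzoate
Conditions: 2-bromopropane (1.1 equiv), K2CO3 (1.1 equiv), DMF, 50 °C
Reagents that add atoms: 2-bromopropane, CC(C)Br
Why: Williamson ether synthesis; once one hydroxyl is alkylated the other is held in a strong hydrogen bond to the ester carbonyl and is far less nucleophilic, so a slight excess of halide should stop at the monoether.

**Step 2**
Reactants: 2 methyl 2-hydroxy-6-isopropoxy-4-methylbenzoate; 3 3-bromo-2-fluoro-5-methoxybenzaldehyde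
Product: 4 methyl 2-(2-bromo-6-formyl-4-methoxyphenoxy)-6-isopropoxy-4-methylbenzoate
Conditions: K2CO3, DMF, 100 °C
Reagents that add atoms: none
Why: Nucleophilic aromatic substitution by addition–elimination: the ortho formyl group stabilises the Meisenheimer adduct, fluoride is the best leaving group for this mechanism, and without a metal the C–Br bond needed later stays intact.

**Step 3**
Reactants: 4 methyl 2-(2-bromo-6-formyl-4-methoxyphenoxy)-6-isopropoxy-4-methylbenzoate
Product: 6 methyl 2-(2-bromo-6-hydroxy-4-methoxyphenoxy)-6-isopropoxy-4-methylbenzoate, via aryl formate 5 (not isolated)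
Conditions: mCPBA, CH2Cl2, 0 °C to rt; then MeOH, cat. TsOH, rt
Reagents that add atoms: meta-chloroperoxybenzoic acid (mCPBA), OOC(=O)c1cccc(Cl)c1
Why: Baeyer–Villiger oxidation of an ortho-aryloxybenzaldehyde (Dakin-type outcome), in which the oxygen-substituted aryl group migrates in the Criegee adduct, followed by acid-catalysed methanolysis of the formate so that no phenoxide is formed that could start a Smiles migration of ring A to the neighbouring oxygen.

**Step 4**
Reactants: 6 methyl 2-(2-bromo-6-hydroxy-4-methoxyphenoxy)-6-isopropoxy-4-methylbenzoate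
Product: 7 methyl 2-(2-bromo-6-isopropoxy-4-methoxyphenoxy)-6-isopropoxy-4-methylbenzoate
Conditions: i-PrOH, PPh3, DIAD, THF, 0 °C to rt
Reagents that add atoms: propan-2-ol, CC(C)O
Why: Mitsunobu etherification alkylates the phenol under near-neutral conditions at or below room temperature, which keeps the ortho-hydroxy diaryl ether away from the hot carbonate conditions that favour Smiles rearrangement.

**Step 5**
Reactants: 8 orcinol (5-methylbenzene-1,3-diol)
Product: 9 1,3-diisopropoxy-5-methylbenzene
Conditions: 2-bromopropane (3 equiv), K2CO3 (3 equiv), DMF, 70 °C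
Reagents that add atoms: 2-bromopropane, CC(C)Br
Why: Double Williamson ether synthesis on a simple resorcinol-type diphenol, with excess secondary halide and carbonate favouring O- over C-alkylation.

**Step 6**
Reactants: 9 1,3-diisopropoxy-5-methylbenzene
Product: 11 1-(2,6-diisopropoxy-4-methylphenyl)ethan-1-one, via aryllithium 10 (not isolated)
Conditions: n-BuLi, THF, 0 °C to rt; then MeC(O)N(OMe)Me, −78 °C to rt; 1 M HCl
Reagents that add atoms: N-methoxy-N-methylacetamide, CC(=O)N(C)OC; n-butyllithium, [Li]CCCC (lithium of 10 only)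
Why: Directed ortho-metalation takes place at the carbon flanked by both alkoxy groups (as known for 1,3-diisopropoxybenzene), and the Weinreb ketone synthesis stops at the ketone through its chelated tetrahedral adduct, giving the 2,6-dioxygenated acetophenone that Friedel–Crafts acetylation (which goes ortho to the methyl group) cannot give.

**Step 7**
Reactants: 7 methyl 2-(2-bromo-6-isopropoxy-4-methoxyphenoxy)-6-isopropoxy-4-methylbenzoate; 11 1-(2,6-diisopropoxy-4-methylphenyl)ethan-1-one
Product: 12 methyl 2-{2-[2-(2,6-diisopropoxy-4-methylphenyl)-2-oxoethyl]-6-isopropoxy-4-methoxyphenoxy}-6-isopropoxy-4-methylbenzoate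
Conditions: Pd2(dba)3 (2.5 mol %), XPhos (6 mol %), K3PO4, toluene, 100 °C
Reagents that add atoms: none
Why: Palladium-catalysed ketone α-arylation (Buchwald–Hartwig type): zerovalent palladium bearing a bulky biaryl phosphine inserts into the ortho-substituted C–Br bond, the methyl ketone enolate formed by the mild base K3PO4 couples at its unhindered carbon, the hindered ester is spared and the bulk of the product prevents a second arylation.

**Step 8**
Reactants: 13 methyl 2-bromo-3-methoxybenzoate
Product: 15 methyl 2-bromo-5-hydroxy-3-methoxybenzoate, via pinacol boronate 14 (not isolated)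
Conditions: [Ir(OMe)(cod)]2 (1.5 mol %), dtbpy (3 mol %), B2pin2 (0.6 equiv), THF, 80 °C; then KHSO5 (as 2KHSO5·KHSO4·K2SO4), acetone–H2O, rt
Reagents that add atoms: potassium peroxymonosulfate KHSO5, [K+].[O-]S(=O)(=O)OO; bis(pinacolato)diboron, CC1(C)OB(OC1(C)C)B1OC(C)(C)C(C)(C)O1 (boryl group of 14 only)
Why: Iridium-catalysed aromatic C–H borylation is governed by sterics and in this 1,2,3-trisubstituted arene only C5–H has no ortho substituent, and oxidation of the C–B bond then puts the hydroxyl para to bromine, so that the halogen sits unambiguously between the ester and the methoxyl, a placement that electrophilic bromination of a 3-hydroxy-5-methoxybenzoate would not guarantee.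

**Step 9**
Reactants: 15 methyl 2-bromo-5-hydroxy-3-methoxybenzoate
Product: 16 methyl 2-bromo-5-isopropoxy-3-methoxybenzoate
Conditions: 2-bromopropane, K2CO3, DMF, 60 °C
Reagents that add atoms: 2-bromopropane, CC(C)Br
Why: Williamson ether synthesis on an unhindered phenol.

**Step 10**
Reactants: 16 methyl 2-bromo-5-isopropoxy-3-methoxybenzoate
Product: 17 2-bromo-5-isopropoxy-3-methoxybenzoic acid
Conditions: LiOH, THF–MeOH–H2O, 50 °C; then 1 M HCl
Reagents that add atoms: lithium hydroxide, [Li+].[OH-]
Why: Saponification of a mono-ortho-substituted methyl benzoate; the aryl bromide and both ethers are inert to hydroxide at this temperature.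

**Step 11**
Reactants: 17 2-bromo-5-isopropoxy-3-methoxybenzoic acid
Product: 18 2-bromo-5-isopropoxy-3-methoxybenzoyl chloride
Conditions: (COCl)2, cat. DMF, CH2Cl2, 0 °C to rt; evaporated and used crude
Reagents that add atoms: oxalyl chloride, O=C(Cl)C(=O)Cl
Why: Acid chloride formation through the catalytic Vilsmeier-type chloroiminium species, a neutral method that leaves ethers and bromide untouched.

**Step 12**
Reactants: 12 methyl 2-{2-[2-(2,6-diisopropoxy-4-methylphenyl)-2-oxoethyl]-6-isopropoxy-4-methoxyphenoxy}-6-isopropoxy-4-methylbenzoate; 18 2-bromo-5-isopropoxy-3-methoxybenzoyl chloride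
Product: 20 1-(2-bromo-5-isopropoxy-3-methoxyphenyl)-3-(2,6-diisopropoxy-4-methylphenyl)-2-{3-isopropoxy-2-[3-isopropoxy-2-(methoxycarbonyl)-5-methylphenoxy]-5-methoxyphenyl}propane-1,3-dione, via lithium enolate 19 (not isolated)
Conditions: LiN(SiMe3)2 (2.2 equiv), toluene, −78 to 0 °C; then 18, 0 °C to rt; 1 M HCl
Reagents that add atoms: lithium bis(trimethylsilyl)amide, [Li]N([Si](C)(C)C)[Si](C)(C)C (lithium of 19 only)
Why: Claisen-type C-acylation of a ketone enolate with an acid chloride: the tight lithium ion pair in toluene favours attack through carbon, and the second equivalent of base stores the more acidic diketone as its enolate, which prevents further acylation and retro-Claisen cleavage.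

**Step 13**
Reactants: 20 1-(2-bromo-5-isopropoxy-3-methoxyphenyl)-3-(2,6-diisopropoxy-4-methylphenyl)-2-{3-isopropoxy-2-[3-isopropoxy-2-(methoxycarbonyl)-5-methylphenoxy]-5-methoxyphenyl}propane-1,3-dione
Product: 22 methyl 2-{2-[7-bromo-3-(2,6-diisopropoxy-4-methylphenyl)-4-isopropoxy-6-methoxy-1-oxo-1H-inden-2-yl]-6-isopropoxy-4-methoxyphenoxy}-6-isopropoxy-4-methylbenzoate, via tertiary 3-hydroxyindanone 21 (not isolated)
Conditions: MeSO3H–CH2Cl2 (1:4), 4 Å molecular sieves, 0 °C to rt
Reagents that add atoms: none
Why: Protonation of the diketone (through its enol tautomer, a hydroxy-substituted pentadienyl-type cation spanning C3a=C7a–C1–C2=C3) makes the ring C carbonyl carbon C3 electrophilic, ring D attacks it with C3a to give after rearomatisation the tertiary benzylic alcohol 21, and acid-catalysed loss of water toward C2–H delivers the fully conjugated indenone 22, which makes the sequence irreversible. The closest known reaction type is the acid-mediated intramolecular Friedel–Crafts hydroxyalkylation–dehydration (cyclodehydration) of 2-aryl-1,3-diaryl-1,3-diketones to 2,3-diarylindenones, a relative of the aromatic Nazarov cyclisation of 3,5-dialkoxyphenyl enones. The single new ring closes in a 5-exo-trig mode with respect to the C3=O bond (equivalently a 4π conrotatory closure of the protonated enol), and no stereocentre needs control because C2 and C3 of 21 both become sp2 in 22. Site selectivity is needed between the two carbons ortho to the benzoyl carbon of ring D and is fixed by the bromine at the future C7, which leaves only C3a, the carbon ortho to the isopropoxy and para to the methoxy group. Selectivity among arenes and ketones lies in the substrate: both ortho carbons of ring C carry oxygen, ring B could reach C3 only through a four-membered ring, ring A would need a seven-membered ring and is deactivated by its ester, and ring D cannot reach its own carbonyl. A non-nucleophilic Brønsted acid is preferred to TiCl4, AlCl3 or BCl3 because chelating Lewis acids would strip the isopropyl groups ortho to the ring C ketone and the freed phenol would close onto the ring D ketone to a chromone.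

**Step 14**
Reactants: 22 methyl 2-{2-[7-bromo-3-(2,6-diisopropoxy-4-methylphenyl)-4-isopropoxy-6-methoxy-1-oxo-1H-inden-2-yl]-6-isopropoxy-4-methoxyphenoxy}-6-isopropoxy-4-methylbenzoate
Product: 23 methyl 2-{2-[3-(2,6-diisopropoxy-4-methylphenyl)-4-isopropoxy-6-methoxy-1-oxo-1H-inden-2-yl]-6-isopropoxy-4-methoxyphenoxy}-6-isopropoxy-4-methylbenzoate
Conditions: Pd(PPh3)4 (10 mol %), HCO2Na, DMF, 100 °C
Reagents that add atoms: none
Why: Palladium-catalysed transfer hydrodehalogenation: zerovalent palladium inserts into the C7–Br bond, which is activated by the ortho carbonyl group, formate exchanges for bromide and loses CO2 to give an aryl palladium hydride, and reductive elimination gives C7–H while the tetrasubstituted enone, ester and ethers are not reduced.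

**Step 15**
Reactants: 23 methyl 2-{2-[3-(2,6-diisopropoxy-4-methylphenyl)-4-isopropoxy-6-methoxy-1-oxo-1H-inden-2-yl]-6-isopropoxy-4-methoxyphenoxy}-6-isopropoxy-4-methylbenzoate
Product: 24 ascomindone B
Conditions: BCl3 (12 equiv), CH2Cl2, −78 to 0 °C; then H2O
Reagents that add atoms: none
Why: Lewis acid ether cleavage: BCl3 removes secondary alkyl aryl ethers through a cation-like isopropyl transfer to chloride at low temperature, whereas the two aryl methyl ethers (neither is ortho to a carbonyl group) and the methyl ester react much more slowly, so all five phenols should be freed selectively.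

**Compound list**
1 | methyl 2,6-dihydroxy-4-methylbenzoate | COC(=O)c1c(O)cc(C)cc1O | starting material
2 | methyl 2-hydroxy-6-isopropoxy-4-methylbenzoate | COC(=O)c1c(O)cc(C)cc1OC(C)C | intermediate
3 | 3-bromo-2-fluoro-5-methoxybenzaldehyde | O=Cc1cc(OC)cc(Br)c1F | starting material
4 | methyl 2-(2-bromo-6-formyl-4-methoxyphenoxy)-6-isopropoxy-4-methylbenzoate | COC(=O)c1c(OC(C)C)cc(C)cc1Oc1c(Br)cc(OC)cc1C=O | intermediate
5 | methyl 2-[2-bromo-6-(formyloxy)-4-methoxyphenoxy]-6-isopropoxy-4-methylbenzoate (aryl formate, not isolated) | COC(=O)c1c(OC(C)C)cc(C)cc1Oc1c(Br)cc(OC)cc1OC=O | intermediate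
6 | methyl 2-(2-bromo-6-hydroxy-4-methoxyphenoxy)-6-isopropoxy-4-methylbenzoate | COC(=O)c1c(OC(C)C)cc(C)cc1Oc1c(Br)cc(OC)cc1O | intermediate
7 | methyl 2-(2-bromo-6-isopropoxy-4-methoxyphenoxy)-6-isopropoxy-4-methylbenzoate | COC(=O)c1c(OC(C)C)cc(C)cc1Oc1c(Br)cc(OC)cc1OC(C)C | intermediate
8 | orcinol (5-methylbenzene-1,3-diol) | Cc1cc(O)cc(O)c1 | starting material
9 | 1,3-diisopropoxy-5-methylbenzene | Cc1cc(OC(C)C)cc(OC(C)C)c1 | intermediate
10 | (2,6-diisopropoxy-4-methylphenyl)lithium (not isolated) | [Li]c1c(OC(C)C)cc(C)cc1OC(C)C | intermediate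
11 | 1-(2,6-diisopropoxy-4-methylphenyl)ethan-1-one | CC(=O)c1c(OC(C)C)cc(C)cc1OC(C)C | intermediate
12 | methyl 2-{2-[2-(2,6-diisopropoxy-4-methylphenyl)-2-oxoethyl]-6-isopropoxy-4-methoxyphenoxy}-6-isopropoxy-4-methylbenzoate (ring C deoxybenzoin) | COC(=O)c1c(OC(C)C)cc(C)cc1Oc1c(CC(=O)c2c(OC(C)C)cc(C)cc2OC(C)C)cc(OC)cc1OC(C)C | intermediate
13 | methyl 2-bromo-3-methoxybenzoate | COC(=O)c1cccc(OC)c1Br | starting material
14 | methyl 2-bromo-3-methoxy-5-(4,4,5,5-tetramethyl-1,3,2-dioxaborolan-2-yl)benzoate (not isolated) | COC(=O)c1cc(B2OC(C)(C)C(C)(C)O2)cc(OC)c1Br | intermediate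
15 | methyl 2-bromo-5-hydroxy-3-methoxybenzoate | COC(=O)c1cc(O)cc(OC)c1Br | intermediate
16 | methyl 2-bromo-5-isopropoxy-3-methoxybenzoate | COC(=O)c1cc(OC(C)C)cc(OC)c1Br | intermediate
17 | 2-bromo-5-isopropoxy-3-methoxybenzoic acid | OC(=O)c1cc(OC(C)C)cc(OC)c1Br | intermediate
18 | 2-bromo-5-isopropoxy-3-methoxybenzoyl chloride | O=C(Cl)c1cc(OC(C)C)cc(OC)c1Br | intermediate
19 | lithium enolate of 12 (geometry of no consequence, not isolated) | [Li]OC(=Cc1cc(OC)cc(OC(C)C)c1Oc1cc(C)cc(OC(C)C)c1C(=O)OC)c1c(OC(C)C)cc(C)cc1OC(C)C | intermediate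
20 | 1-(2-bromo-5-isopropoxy-3-methoxyphenyl)-3-(2,6-diisopropoxy-4-methylphenyl)-2-{3-isopropoxy-2-[3-isopropoxy-2-(methoxycarbonyl)-5-methylphenoxy]-5-methoxyphenyl}propane-1,3-dione (racemic, C2 epimerisable) | O=C(c1cc(OC(C)C)cc(OC)c1Br)C(c1cc(OC)cc(OC(C)C)c1Oc1cc(C)cc(OC(C)C)c1C(=O)OC)C(=O)c1c(OC(C)C)cc(C)cc1OC(C)C | intermediate
21 | methyl 2-{2-[7-bromo-3-(2,6-diisopropoxy-4-methylphenyl)-3-hydroxy-4-isopropoxy-6-methoxy-1-oxo-2,3-dihydro-1H-inden-2-yl]-6-isopropoxy-4-methoxyphenoxy}-6-isopropoxy-4-methylbenzoate (racemic diastereomer mixture, not isolated) | O=C1C(c3cc(OC)cc(OC(C)C)c3Oc3cc(C)cc(OC(C)C)c3C(=O)OC)C(O)(c3c(OC(C)C)cc(C)cc3OC(C)C)c2c(OC(C)C)cc(OC)c(Br)c12 | intermediate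
22 | methyl 2-{2-[7-bromo-3-(2,6-diisopropoxy-4-methylphenyl)-4-isopropoxy-6-methoxy-1-oxo-1H-inden-2-yl]-6-isopropoxy-4-methoxyphenoxy}-6-isopropoxy-4-methylbenzoate | O=C1C(c3cc(OC)cc(OC(C)C)c3Oc3cc(C)cc(OC(C)C)c3C(=O)OC)=C(c3c(OC(C)C)cc(C)cc3OC(C)C)c2c(OC(C)C)cc(OC)c(Br)c12 | intermediate
23 | methyl 2-{2-[3-(2,6-diisopropoxy-4-methylphenyl)-4-isopropoxy-6-methoxy-1-oxo-1H-inden-2-yl]-6-isopropoxy-4-methoxyphenoxy}-6-isopropoxy-4-methylbenzoate | O=C1C(c3cc(OC)cc(OC(C)C)c3Oc3cc(C)cc(OC(C)C)c3C(=O)OC)=C(c3c(OC(C)C)cc(C)cc3OC(C)C)c2c(OC(C)C)cc(OC)cc12 | intermediate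
24 | ascomindone B, methyl 2-{2-[3-(2,6-dihydroxy-4-methylphenyl)-4-hydroxy-6-methoxy-1-oxo-1H-inden-2-yl]-6-hydroxy-4-methoxyphenoxy}-6-hydroxy-4-methylbenzoate | COC(=O)c1c(O)cc(C)cc1Oc1c(O)cc(OC)cc1C1=C(c2c(O)cc(C)cc2O)c2c(O)cc(OC)cc2C1=O | target

**Step count**
Total steps: 15. Longest linear sequence: 9 steps (1, 2, 3, 4, 7, 12, 13, 14, 15).

**Steps most likely to fail**

Step 13 (ring closure). Three processes may defeat it.
- The arene carries a deactivating acyl group and must attack a carbonyl shielded by two ortho isopropoxy groups, so closure may be too slow.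
- Ipso-protonation of ring C with loss of the acyl chain may then compete.
- Loss of an ortho isopropyl group followed by closure through oxygen may also compete.

The fallback lowers C1 to the methylene level, so that ring D becomes an undeactivated 3,5-dialkoxybenzyl nucleophile, and restores the ketone after ring closure. It sets out from 16 and 12 and returns at 22.
- 16 is reduced with i-Bu2AlH (CH2Cl2, −78 to 0 °C) to (2-bromo-5-isopropoxy-3-methoxyphenyl)methanol F1.
- PBr3 (CH2Cl2, 0 °C) converts it to 2-bromo-1-(bromomethyl)-5-isopropoxy-3-methoxybenzene F2.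
- Enolate 19, made from 12 as in step 12, is C-alkylated with F2 (THF, −78 °C to rt) to the 1,2,3-triarylpropan-1-one F3.
- Mild acid (TsOH, toluene, 60 °C) should close the same C3–C3a bond by the classical indene cyclodehydration of β-aryl ketones, giving the 7-bromo-2,3-diaryl-1H-indene F4.
- Carbanion autoxidation of its doubly activated C1 methylene (Cs2CO3, O2, DMSO, rt) then gives 22.

Step 12 (C-acylation). The congested enolate may be acylated on oxygen instead of carbon. On warming it may also attack the ring A ester intramolecularly. The fallback replaces acylation by aldol addition and oxidation. It sets out from 18 and 12 and returns at 20.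
- 18 is reduced with LiAlH(Ot-Bu)3 (THF, −78 °C) to 2-bromo-5-isopropoxy-3-methoxybenzaldehyde F5.
- Enolate 19 adds to it at −78 °C, where only attack through carbon leads to a stable adduct, giving the β-hydroxy ketone F6 as a diastereomer mixture.
- Dess–Martin periodinane (NaHCO3, CH2Cl2, rt) oxidises the carbinol to 20.

Step 2 (diaryl ether). The phenoxide is hindered and ester-flanked. The fluoride carbon has two ortho substituents and a deactivating para methoxyl. Attack may therefore be too slow, and long heating degrades the aldehyde. The fallback forms the C–O bond intramolecularly by a Smiles rearrangement of a depside. It sets out from 2 and returns at 4.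
- 2 is saponified (KOH, aqueous DMSO, 80 °C, cold acidification) to 2-hydroxy-6-isopropoxy-4-methylbenzoic acid F7.
- F7 is esterified with commercial 3-bromo-2-hydroxy-5-methoxybenzaldehyde ((CF3CO)2O, toluene, rt) to the depside 2-bromo-6-formyl-4-methoxyphenyl 2-hydroxy-6-isopropoxy-4-methylbenzoate F8.
- K2CO3 in DMSO at rt lets the ring A phenoxide attack the ipso carbon of ring B, which is activated by the ortho formyl group, through a six-membered spiro adduct. Carboxylate is expelled to give 2-(2-bromo-6-formyl-4-methoxyphenoxy)-6-isopropoxy-4-methylbenzoic acid F9.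
- MeI and K2CO3 esterify F9 to 4.

**Further compounds**
F1 | step 13 | (2-bromo-5-isopropoxy-3-methoxyphenyl)methanol | OCc1cc(OC(C)C)cc(OC)c1Br
F2 | step 13 | 2-bromo-1-(bromomethyl)-5-isopropoxy-3-methoxybenzene | BrCc1cc(OC(C)C)cc(OC)c1Br
F3 | step 13 | methyl 2-{2-[1-(2-bromo-5-isopropoxy-3-methoxyphenyl)-3-(2,6-diisopropoxy-4-methylphenyl)-3-oxopropan-2-yl]-6-isopropoxy-4-methoxyphenoxy}-6-isopropoxy-4-methylbenzoate (racemic) | O=C(c1c(OC(C)C)cc(C)cc1OC(C)C)C(Cc1cc(OC(C)C)cc(OC)c1Br)c1cc(OC)cc(OC(C)C)c1Oc1cc(C)cc(OC(C)C)c1C(=O)OC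
F4 | step 13 | methyl 2-{2-[7-bromo-3-(2,6-diisopropoxy-4-methylphenyl)-4-isopropoxy-6-methoxy-1H-inden-2-yl]-6-isopropoxy-4-methoxyphenoxy}-6-isopropoxy-4-methylbenzoate | C1C(c3cc(OC)cc(OC(C)C)c3Oc3cc(C)cc(OC(C)C)c3C(=O)OC)=C(c3c(OC(C)C)cc(C)cc3OC(C)C)c2c(OC(C)C)cc(OC)c(Br)c12
F5 | step 12 | 2-bromo-5-isopropoxy-3-methoxybenzaldehyde | O=Cc1cc(OC(C)C)cc(OC)c1Br
F6 | step 12 | methyl 2-{2-[1-(2-bromo-5-isopropoxy-3-methoxyphenyl)-1-hydroxy-3-(2,6-diisopropoxy-4-methylphenyl)-3-oxopropan-2-yl]-6-isopropoxy-4-methoxyphenoxy}-6-isopropoxy-4-methylbenzoate (racemic diastereomer mixture) | OC(c1cc(OC(C)C)cc(OC)c1Br)C(c1cc(OC)cc(OC(C)C)c1Oc1cc(C)cc(OC(C)C)c1C(=O)OC)C(=O)c1c(OC(C)C)cc(C)cc1OC(C)C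
F7 | step 2 | 2-hydroxy-6-isopropoxy-4-methylbenzoic acid | OC(=O)c1c(O)cc(C)cc1OC(C)C
F8 | step 2 | 2-bromo-6-formyl-4-methoxyphenyl 2-hydroxy-6-isopropoxy-4-methylbenzoate | O=Cc1cc(OC)cc(Br)c1OC(=O)c1c(O)cc(C)cc1OC(C)C
F9 | step 2 | 2-(2-bromo-6-formyl-4-methoxyphenoxy)-6-isopropoxy-4-methylbenzoic acid | OC(=O)c1c(OC(C)C)cc(C)cc1Oc1c(Br)cc(OC)cc1C=O
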